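**Plan**
- Retrosynthesis: the aryl–CH2 bond of the methylene bridge is cut first (aryl C–H nucleophile plus pyranone-CH2 electrophile), then the pyranone C3–CH2 bond (Mannich). In the aryl half the C-prenyl bond (Claisen–Cope), the O–Me bond and the aryl–acyl bond (Friedel–Crafts) are cut; in the pyranone half the lactone C–O bond and the C4–C5 bond of a 3,5-diketo ester.
- Forward: the benzene ring is bought as phloroglucinol and decorated in the order acyl, 2 × MOM, O-prenyl, C-prenyl, O-methyl, deprotection. The pyranone ring is built by dianion acylation and lactonisation. The two halves are joined last, in a biomimetic step.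
- Enabling feature: C3 of the 4-hydroxy-2-pyranone is an enol carbon between two carbonyl-type carbons, so its CH2NMe2 Mannich base loses amine to give a 3-methylene-pyran-2,4-dione. The phloroglucinol ring of the partner has a single unsubstituted carbon (between the 4-OH and the 6-OMe, para to the chelated 2-OH) to capture it.
- Stereochemistry: the only stereocentre, (R) in the 2-methylbutanoyl group, is bought with (R)-2-methylbutanoic acid and carried through under non-enolising conditions.

Key step: step 11

Remark: the stereodescriptor C(=O)[C@H](C)CC is read as (R); (R)-2-methylbutanoic acid of high enantiomeric purity is assumed to be purchasable.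

**Step 1**
Reactants: 1 (R)-2-methylbutanoic acid
Product: 2 (R)-2-methylbutanoyl chloride
Conditions: (COCl)2 (1.2 eq), cat. DMF, CH2Cl2, 0 °C to rt; volatiles removed cold, used directly
Reagents that add atoms: oxalyl chloride ClC(=O)C(=O)Cl
Why: Acid chloride formation through the Vilsmeier-type chloroiminium species runs without base, so no ketene can form and the α-stereocentre should be retained.

**Step 2**
Reactants: 2 (R)-2-methylbutanoyl chloride; 3 phloroglucinol (benzene-1,3,5-triol)
Product: 4 (R)-2-methyl-1-(2,4,6-trihydroxyphenyl)butan-1-one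
Conditions: AlCl3 (3.5 eq), PhNO2/CH2Cl2, 0 °C to rt; ice/1 M HCl work-up
Reagents that add atoms: none
Why: Friedel–Crafts C-acylation of the symmetric, highly activated triol should stop at the mono-ketone because the aluminium-chelated aryl ketone is deactivated, and the stereocentre is carried over from 2.

**Step 3**
Reactants: 4 (R)-2-methyl-1-(2,4,6-trihydroxyphenyl)butan-1-one
Product: 5 (R)-1-[2-hydroxy-4,6-bis(methoxymethoxy)phenyl]-2-methylbutan-1-one
Conditions: MOMCl (2.3 eq), i-Pr2NEt (3 eq), CH2Cl2, 0 °C to rt
Reagents that add atoms: chloromethyl methyl ether COCCl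
Why: MOM etherification should take the two more acidic, non-chelated hydroxyls and leave the one hydroxyl that is hydrogen-bonded to the ketone, as is usual for acylphloroglucinols.

**Step 4**
Reactants: 5 (R)-1-[2-hydroxy-4,6-bis(methoxymethoxy)phenyl]-2-methylbutan-1-one
Product: 6 (R)-1-[2,4-bis(methoxymethoxy)-6-(3-methylbut-2-en-1-yloxy)phenyl]-2-methylbutan-1-one
Conditions: prenol (1.5 eq), PPh3 (1.5 eq), DIAD (1.5 eq), THF, 0 °C to rt
Reagents that add atoms: 3-methylbut-2-en-1-ol CC(C)=CCO
Why: Mitsunobu etherification of the remaining chelated phenol with a primary allylic alcohol is neutral, so the enolisable ketone is not exposed to base, and SN2 attack at the primary carbon gives the linear prenyl ether.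

**Step 5**
Reactants: 6 (R)-1-[2,4-bis(methoxymethoxy)-6-(3-methylbut-2-en-1-yloxy)phenyl]-2-methylbutan-1-one
Product: 9 (R)-1-[6-hydroxy-2,4-bis(methoxymethoxy)-3-(3-methylbut-2-en-1-yl)phenyl]-2-methylbutan-1-one, via ortho-dienone 7 (not isolated), via para-dienone 8 (not isolated)
Conditions: PhNEt2, 190–200 °C, degassed, sealed tube
Reagents that add atoms: none
Why: Aromatic Claisen rearrangement to the free ortho carbon followed by Cope shift (para-Claisen) should deliver the normal prenyl group to the carbon para to the ether oxygen, that is between the two MOM ethers, and tautomerisation then gives the chelated phenol; the ketone stereocentre takes no part.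

**Step 6**
Reactants: 9 (R)-1-[6-hydroxy-2,4-bis(methoxymethoxy)-3-(3-methylbut-2-en-1-yl)phenyl]-2-methylbutan-1-one
Product: 10 (R)-1-[6-methoxy-2,4-bis(methoxymethoxy)-3-(3-methylbut-2-en-1-yl)phenyl]-2-methylbutan-1-one
Conditions: MeI (3 eq), K2CO3 (2 eq), DMF, rt
Reagents that add atoms: iodomethane CI
Why: Williamson O-methylation of the only free phenol; carbonate is too weak a base to enolise the hindered, twisted aryl ketone.

**Step 7**
Reactants: 10 (R)-1-[6-methoxy-2,4-bis(methoxymethoxy)-3-(3-methylbut-2-en-1-yl)phenyl]-2-methylbutan-1-one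
Product: 11 (R)-1-[2,4-dihydroxy-6-methoxy-3-(3-methylbut-2-en-1-yl)phenyl]-2-methylbutan-1-one
Conditions: 3 M HCl (aq), MeOH, rt to 40 °C, monitored closely
Reagents that add atoms: none
Why: Acid-catalysed acetal exchange with methanol removes both MOM groups under conditions mild enough that the prenyl alkene should not cyclise onto the flanking phenols and the aryl methyl ether is untouched.

**Step 8**
Reactants: 12 methyl 3-oxopentanoate
Product: 14 methyl 4-methyl-3,5-dioxoheptanoate (racemic at C4, enol mixture), via sodium lithium dianion 13 (not isolated)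
Conditions: NaH (1.1 eq), THF, 0 °C; n-BuLi (1.05 eq), 0 °C; then EtC(O)N(OMe)Me (1.0 eq), −78 to 0 °C; cold 1 M HCl quench
Reagents that add atoms: N-methoxy-N-methylpropanamide CCC(=O)N(C)OC
Why: Huckin–Weiler dianion chemistry places the electrophile at the more reactive γ-carbon, and the Weinreb amide holds the adduct as a stable chelate until work-up, so single C-acylation should result.

**Step 9**
Reactants: 14 methyl 4-methyl-3,5-dioxoheptanoate
Product: 15 6-ethyl-4-hydroxy-5-methyl-2H-pyran-2-one
Conditions: DBU (1.5 eq), toluene, reflux; then 1 M HCl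
Reagents that add atoms: none
Why: Base-mediated lactonisation of the C5 enol oxygen onto the methyl ester (6-exo-trig) followed by enolisation gives the 4-hydroxy-2-pyranone, driven by formation of the stabilised pyranone anion.

**Step 10**
Reactants: 15 6-ethyl-4-hydroxy-5-methyl-2H-pyran-2-one
Product: 16 3-[(dimethylamino)methyl]-6-ethyl-4-hydroxy-5-methyl-2H-pyran-2-one (zwitterion)
Conditions: CH2(NMe2)2 (1.5 eq), CH2Cl2, 0 °C, 15 added slowly to the aminal; solid collected and used without chromatography
Reagents that add atoms: bis(dimethylamino)methane CN(C)CN(C)C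
Why: Mannich aminomethylation: the acidic 4-hydroxyl protonates the aminal to the iminium ion, which is taken up by C3, the only nucleophilic ring carbon; inverse addition and precipitation of the internal salt should suppress onward reaction.

**Step 11**
Reactants: 16 3-[(dimethylamino)methyl]-6-ethyl-4-hydroxy-5-methyl-2H-pyran-2-one; 11 (R)-1-[2,4-dihydroxy-6-methoxy-3-(3-methylbut-2-en-1-yl)phenyl]-2-methylbutan-1-one
Product: 18 3-{[2,4-dihydroxy-6-methoxy-5-[(2R)-2-methylbutanoyl]-3-(3-methylbut-2-en-1-yl)phenyl]methyl}-6-ethyl-4-hydroxy-5-methyl-2H-pyran-2-one, via methylene-pyrandione 17 (not isolated)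
Conditions: 16 (1.2 eq), 11 (1.0 eq), 1,4-dioxane, 70–80 °C, slow N2 sweep; brief cold dilute citric acid work-up
Reagents that add atoms: none
Why: Thermal E1cB loss of dimethylamine from the zwitterionic Mannich base should generate the cross-conjugated 3-methylene-pyran-2,4-dione 17, and the single unsubstituted carbon of the phloroglucinol ring of 11 adds to its exocyclic methylene in conjugate fashion, after which both rings regain their enol/aromatic forms. The closest known reaction type is the biomimetic Mannich-base (carba-Betti, quinone-methide-type) alkylation of acylphloroglucinols by 4-hydroxy-2-pyranones used for methylene-bridged phloroglucinyl pyranones. No ring is closed and no stereocentre is formed; the (R) centre is remote from the reacting atoms. The step needs C- over O-alkylation, cross- over homo-coupling, and no hetero-Diels–Alder capture of 17 by the prenyl alkene. Regiochemistry is fixed because every other ring carbon of 11 is substituted, and O-adducts are expected to revert to 17 and funnel to the C-adduct. Cross-coupling is favoured because the CH2 unit is placed on the pyranone beforehand (C3 of 16 is blocked), 17 is released slowly with 11 already present, and the temperature is kept moderate.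

**Compound list**
1 | (R)-2-methylbutanoic acid | CC[C@@H](C)C(=O)O | starting material
2 | (R)-2-methylbutanoyl chloride | CC[C@@H](C)C(=O)Cl | intermediate
3 | phloroglucinol (benzene-1,3,5-triol) | Oc1cc(O)cc(O)c1 | starting material
4 | (R)-2-methyl-1-(2,4,6-trihydroxyphenyl)butan-1-one | CC[C@@H](C)C(=O)c1c(O)cc(O)cc1O | intermediate
5 | (R)-1-[2-hydroxy-4,6-bis(methoxymethoxy)phenyl]-2-methylbutan-1-one | CC[C@@H](C)C(=O)c1c(O)cc(OCOC)cc1OCOC | intermediate
6 | (R)-1-[2,4-bis(methoxymethoxy)-6-(3-methylbut-2-en-1-yloxy)phenyl]-2-methylbutan-1-one | CC[C@@H](C)C(=O)c1c(OCC=C(C)C)cc(OCOC)cc1OCOC | intermediate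
7 | ortho-dienone: 3,5-bis(methoxymethoxy)-6-(2-methylbut-3-en-2-yl)-2-[(2R)-2-methylbutanoyl]cyclohexa-2,4-dien-1-one (ring sp3 centre undefined) | CC[C@@H](C)C(=O)C1=C(OCOC)C=C(OCOC)C(C(C)(C)C=C)C1=O | intermediate
8 | para-dienone: 3,5-bis(methoxymethoxy)-4-(3-methylbut-2-en-1-yl)-2-[(2R)-2-methylbutanoyl]cyclohexa-2,5-dien-1-one (ring sp3 centre undefined) | CC[C@@H](C)C(=O)C1=C(OCOC)C(CC=C(C)C)C(OCOC)=CC1=O | intermediate
9 | (R)-1-[6-hydroxy-2,4-bis(methoxymethoxy)-3-(3-methylbut-2-en-1-yl)phenyl]-2-methylbutan-1-one | CC[C@@H](C)C(=O)c1c(O)cc(OCOC)c(CC=C(C)C)c1OCOC | intermediate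
10 | (R)-1-[6-methoxy-2,4-bis(methoxymethoxy)-3-(3-methylbut-2-en-1-yl)phenyl]-2-methylbutan-1-one | CC[C@@H](C)C(=O)c1c(OC)cc(OCOC)c(CC=C(C)C)c1OCOC | intermediate
11 | (R)-1-[2,4-dihydroxy-6-methoxy-3-(3-methylbut-2-en-1-yl)phenyl]-2-methylbutan-1-one | CC[C@@H](C)C(=O)c1c(OC)cc(O)c(CC=C(C)C)c1O | intermediate
12 | methyl 3-oxopentanoate | CCC(=O)CC(=O)OC | starting material
13 | sodium lithium dianion of methyl 3-oxopentanoate | C[CH-]C(=O)[CH-]C(=O)OC.[Na+].[Li+] | intermediate
14 | methyl 4-methyl-3,5-dioxoheptanoate (racemic) | CCC(=O)C(C)C(=O)CC(=O)OC | intermediate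
15 | 6-ethyl-4-hydroxy-5-methyl-2H-pyran-2-one | CCc1oc(=O)cc(O)c1C | intermediate
16 | 3-[(dimethylamino)methyl]-6-ethyl-4-hydroxy-5-methyl-2H-pyran-2-one | CCc1oc(=O)c(CN(C)C)c(O)c1C | intermediate
17 | 6-ethyl-5-methyl-3-methylidene-2H-pyran-2,4(3H)-dione | CCC1=C(C)C(=O)C(=C)C(=O)O1 | intermediate
18 | 3-{[2,4-dihydroxy-6-methoxy-5-[(2R)-2-methylbutanoyl]-3-(3-methylbut-2-en-1-yl)phenyl]methyl}-6-ethyl-4-hydroxy-5-methyl-2H-pyran-2-one | CCc1oc(=O)c(Cc2c(O)c(CC=C(C)C)c(O)c(C(=O)[C@H](C)CC)c2OC)c(O)c1C | target

**Summary**
Total step count: 11. Longest linear sequence: 8 steps (steps 1–7, then 11); the pyranone branch (steps 8–10) is convergent.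

**Steps most likely to fail**

1. Step 11. The methide may be consumed by retro-Mannich and self-condensation of the pyranone, by persistent O-alkylation, or by cycloaddition to the prenyl alkene before the aryl carbon captures it. Fallback with reversed roles, setting out from 11 and 15 and returning at 18: compound 11 is aminomethylated at its only free ring carbon with bis(dimethylamino)methane (CH2Cl2, rt) to give the aryl Mannich base (R)-1-{3-[(dimethylamino)methyl]-4,6-dihydroxy-2-methoxy-5-(3-methylbut-2-en-1-yl)phenyl}-2-methylbutan-1-one F1. F1 is then heated with pyranone 15 (toluene, 80–100 °C), so that the phloroglucinol-derived ortho-quinone methide is trapped by the nucleophilic C3 of 15, which should give 18 directly.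

2. Step 5. The ortho-dienone may tautomerise before the Cope shift, giving the reverse-prenyl ortho isomer, and the ketone may enolise at 200 °C with erosion of enantiomeric purity. Fallback by direct C-prenylation, setting out from 5 and returning at 11: 5 is O-methylated (MeI, K2CO3, DMF) to (R)-1-[2-methoxy-4,6-bis(methoxymethoxy)phenyl]-2-methylbutan-1-one F2. The MOM groups are removed (HCl, MeOH, rt) to give (R)-1-(2,4-dihydroxy-6-methoxyphenyl)-2-methylbutan-1-one F3. F3 is C-prenylated with prenyl bromide and DBU in THF at 0 °C to rt, which should favour the carbon between the two hydroxyls and give 11 after chromatographic removal of the regioisomer and O-prenyl ethers.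

3. Step 2. Enolisation or ketene formation at the acyl chloride or aluminium-bound ketone stage may erode the stereocentre, and over-acylation may compete. Fallback by aryllithium acylation, setting out from 2 and 3 and returning at 5: phloroglucinol 3 is converted (NaH, MOMCl, DMF) into 1,3,5-tris(methoxymethoxy)benzene F4. Chloride 2 is converted (MeNHOMe·HCl, pyridine, CH2Cl2, 0 °C) into the Weinreb amide (R)-N-methoxy-N,2-dimethylbutanamide F5. F4 is lithiated between two MOM ethers (n-BuLi, THF, 0 °C) and added to F5 at −78 °C to give (R)-2-methyl-1-[2,4,6-tris(methoxymethoxy)phenyl]butan-1-one F6. Chelation-assisted removal of one MOM group ortho to the carbonyl (cat. I2, MeOH, rt) should give 5.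

**Further compounds**
F1 | step 11 | (R)-1-{3-[(dimethylamino)methyl]-4,6-dihydroxy-2-methoxy-5-(3-methylbut-2-en-1-yl)phenyl}-2-methylbutan-1-one | CC[C@@H](C)C(=O)c1c(OC)c(CN(C)C)c(O)c(CC=C(C)C)c1O
F2 | step 5 | (R)-1-[2-methoxy-4,6-bis(methoxymethoxy)phenyl]-2-methylbutan-1-one | CC[C@@H](C)C(=O)c1c(OC)cc(OCOC)cc1OCOC
F3 | step 5 | (R)-1-(2,4-dihydroxy-6-methoxyphenyl)-2-methylbutan-1-one | CC[C@@H](C)C(=O)c1c(OC)cc(O)cc1O
F4 | step 2 | 1,3,5-tris(methoxymethoxy)benzene | COCOc1cc(OCOC)cc(OCOC)c1
F5 | step 2 | (R)-N-methoxy-N,2-dimethylbutanamide | CC[C@@H](C)C(=O)N(C)OC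
F6 | step 2 | (R)-2-methyl-1-[2,4,6-tris(methoxymethoxy)phenyl]butan-1-one | CC[C@@H](C)C(=O)c1c(OCOC)cc(OCOC)cc1OCOC
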